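**Retrosynthetic overview**

1. Manassantin B1 ⇒ benzyl ether of the ring-A phenol (removed last) ⇒ both side-chain carbinols by Felkin–Anh reduction ⇒ both aryl ether bonds by double SN2 (inversion) of a lactate-derived α-tosyloxy ketone on the core diphenol.
2. Core diphenol ⇒ 2,5-diaryl-4-methyl-3-methylideneoxolane; the C3 methyl is carried as an exocyclic methylene and set afterwards by hydrogenation anti to ring A.
3. Key disconnection: the oxolane is the only ring formed (all benzene rings are bought). It is closed in one operation by making C4–C5 (catalyst-controlled syn-crotylboration of the ring-B aldehyde) and O1–C2 (SN2 of the new C5 alkoxide on a phosphate at C2).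
4. Enabling feature: C2 is benzylic to ring A and lies 1,4 to O1 across C5–C4–C3, and C3 carries a methyl that can be an exocyclic CH2; this makes C2 allylic as well and turns C3–CH2–B into an allylboron handle with C4 as the nucleophilic γ-carbon.
5. The crotylboronate comes from the ring-A aldehyde by asymmetric propynylation, hydroxyl-directed trans-hydrostannation/iodination, Negishi borylmethylation and phosphorylation; a para-tosyloxy group on each ring protects the phenols and keeps C2 from ionising.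

Key step: step 7

Assumption: 3-(benzyloxy)-4-hydroxybenzaldehyde and (S)-2-hydroxy-N-methoxy-N-methylpropanamide are taken as catalogue compounds, and the sense of induction in the ligand-controlled steps 2 and 7 is assigned by analogy with simple aryl aldehydes (the antipodal ligand would be used otherwise).

**Route**

Step 1
Reactants: 1 3-(benzyloxy)-4-hydroxybenzaldehyde
Product: 2 2-(benzyloxy)-4-formylphenyl 4-methylbenzenesulfonate
Conditions: TsCl, Et3N, DMAP (cat.), CH2Cl2, 0 °C to rt
Reagents that add atoms: 4-methylbenzenesulfonyl chloride (TsCl), Cc1ccc(cc1)S(Cl)(=O)=O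
Why: O-sulfonylation of the phenol (DMAP nucleophilic catalysis) protects it and places an electron-withdrawing group para to the future C2, which is needed later to suppress benzylic ionisation.

Step 2
Reactants: 2 2-(benzyloxy)-4-formylphenyl 4-methylbenzenesulfonate
Product: 3 2-(benzyloxy)-4-[(1S)-1-hydroxybut-2-yn-1-yl]phenyl 4-methylbenzenesulfonate
Conditions: propyne, Et2Zn, (R)-BINOL (20 mol%), Ti(OiPr)4 (50 mol%), Cy2NH (5 mol%), Et2O/THF, rt; aq. NH4Cl
Reagents that add atoms: propyne, CC#C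
Why: Catalytic asymmetric alkynylzinc addition to an aryl aldehyde (BINOL–titanium alkynylation), in which the ligand selects the aldehyde face and should set the (S) carbinol centre that later becomes C2.

Step 3
Reactants: 3 2-(benzyloxy)-4-[(1S)-1-hydroxybut-2-yn-1-yl]phenyl 4-methylbenzenesulfonate
Product: 5 2-(benzyloxy)-4-[(1S,2Z)-1-hydroxy-2-iodobut-2-en-1-yl]phenyl 4-methylbenzenesulfonate, via vinylstannane 4 (not isolated)
Conditions: Bu3SnH, [Cp*RuCl]4 (2.5 mol%), CH2Cl2, rt; then I2, 0 °C
Reagents that add atoms: iodine, II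
Why: Hydroxyl-directed ruthenium-catalysed trans-hydrostannation should place tin on the alkyne carbon next to the carbinol with hydrogen trans to it, and iododestannylation with retention then gives the (Z)-iodide in which iodine and the methyl group are cis.

Step 4
Reactants: 5 2-(benzyloxy)-4-[(1S,2Z)-1-hydroxy-2-iodobut-2-en-1-yl]phenyl 4-methylbenzenesulfonate
Product: 6 2-(benzyloxy)-4-[(1R,2E)-1-hydroxy-2-[(4,4,5,5-tetramethyl-1,3,2-dioxaborolan-2-yl)methyl]but-2-en-1-yl]phenyl 4-methylbenzenesulfonate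
Conditions: IZnCH2Bpin (2.5 equiv, from ICH2Bpin and Zn), Pd(PPh3)4 (5 mol%), THF, 40 °C
Reagents that add atoms: [(4,4,5,5-tetramethyl-1,3,2-dioxaborolan-2-yl)methyl]zinc iodide, I[Zn]CB1OC(C)(C)C(C)(C)O1
Why: Negishi cross-coupling of the alkenyl iodide proceeds with retention of alkene geometry, so the CH2B group ends up cis to the methyl group (crotylboronate of the Z type), while the carbinol centre is untouched and is (R) only through a change of CIP priority.

Step 5
Reactants: 6 2-(benzyloxy)-4-[(1R,2E)-1-hydroxy-2-[(4,4,5,5-tetramethyl-1,3,2-dioxaborolan-2-yl)methyl]but-2-en-1-yl]phenyl 4-methylbenzenesulfonate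
Product: 7 2-(benzyloxy)-4-[(1R,2E)-1-[(diethoxyphosphoryl)oxy]-2-[(4,4,5,5-tetramethyl-1,3,2-dioxaborolan-2-yl)methyl]but-2-en-1-yl]phenyl 4-methylbenzenesulfonate
Conditions: ClP(O)(OEt)2, Et3N, DMAP (cat.), CH2Cl2, 0 °C; used promptly
Reagents that add atoms: diethyl chlorophosphate, CCOP(Cl)(=O)OCC
Why: O-phosphorylation (retention at carbon) turns the hydroxyl into a leaving group that should survive the Brønsted acid of step 7 because the para-tosyloxy group disfavours ionisation of the benzylic, allylic C–O bond.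

Step 6
Reactants: 8 vanillin (4-hydroxy-3-methoxybenzaldehyde)
Product: 9 4-formyl-2-methoxyphenyl 4-methylbenzenesulfonate
Conditions: TsCl, Et3N, DMAP (cat.), CH2Cl2, 0 °C to rt
Reagents that add atoms: 4-methylbenzenesulfonyl chloride (TsCl), Cc1ccc(cc1)S(Cl)(=O)=O
Why: O-sulfonylation protects the ring-B phenol with a group that is stable to acid, organometallics and hydrogenation and is removed together with the ring-A tosylate in step 9.

Step 7
Reactants: 7 2-(benzyloxy)-4-[(1R,2E)-1-[(diethoxyphosphoryl)oxy]-2-[(4,4,5,5-tetramethyl-1,3,2-dioxaborolan-2-yl)methyl]but-2-en-1-yl]phenyl 4-methylbenzenesulfonate (1.2 equiv); 9 4-formyl-2-methoxyphenyl 4-methylbenzenesulfonate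
Product: 11 2-(benzyloxy)-4-[(2S,4R,5S)-5-{3-methoxy-4-[(4-methylbenzenesulfonyl)oxy]phenyl}-4-methyl-3-methylideneoxolan-2-yl]phenyl 4-methylbenzenesulfonate, via pinacol borate 10 (not isolated)
Conditions: (S)-TRIP [(S)-3,3′-bis(2,4,6-triisopropylphenyl)-1,1′-binaphthyl-2,2′-diyl hydrogen phosphate] (5 mol%), 4 Å MS, toluene, −30 to 0 °C; then KOtBu, THF, −30 °C to rt
Reagents that add atoms: none
Why: The chiral phosphoric acid activates the pinacol boronate by hydrogen bonding and aldehyde 9 adds through a closed six-membered chair transition state (asymmetric crotylboration, the closest known reaction type), forming C4–C5 with allyl transposition so that C3 becomes an exocyclic methylene. Because the methyl on the γ-carbon is cis to CH2B it sits axial while the aryl group of 9 sits equatorial, which gives the 4,5-syn pair, and the catalyst selects the Si face of 9, so C5 (S) and C4 (R) are set by the catalyst together with the alkene geometry. tert-Butoxide then converts borate 10 into the potassium alkoxide, which displaces the diethyl phosphate at C2 in a 5-exo-tet SN2 reaction (intramolecular Williamson etherification), closing the oxolane ring with inversion so that the (R) centre of 7 becomes (2S) with ring A trans to ring B. The sequence is the chiral, substituted version of the known annulation of aldehydes with 2-(halomethyl)allyl metal reagents (trimethylenemethane equivalents) to 3-methylenetetrahydrofurans, and of γ-chloroallylboration followed by base-induced epoxide closure. The step needs clean SN2 at C2 rather than ionisation, allylic transposition or 5-endo SN2′ attack at the methylene carbon; this should be secured by the allylic and benzylic activation of C2 towards backside attack, by the para-tosyloxy group on ring A that destabilises a benzylic cation, and by the 1,4-relationship of the alkoxide oxygen and C2. The stereocentre of 7 is remote from the reacting allyl terminus, so the facial selectivity of the C–C bond formation is expected to be catalyst-controlled.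

Step 8
Reactants: 11 2-(benzyloxy)-4-[(2S,4R,5S)-5-{3-methoxy-4-[(4-methylbenzenesulfonyl)oxy]phenyl}-4-methyl-3-methylideneoxolan-2-yl]phenyl 4-methylbenzenesulfonate
Product: 12 2-(benzyloxy)-4-[(2S,3R,4R,5S)-5-{3-methoxy-4-[(4-methylbenzenesulfonyl)oxy]phenyl}-3,4-dimethyloxolan-2-yl]phenyl 4-methylbenzenesulfonate
Conditions: H2 (1 atm), [Ir(cod)(PCy3)(py)]PF6 (5 mol%), CH2Cl2, rt
Reagents that add atoms: none
Why: Homogeneous hydrogenation of the 1,1-disubstituted exocyclic alkene, in which the C2 aryl and the C4 methyl should sit pseudoaxial on opposite faces to relieve allylic strain, so that the bulky cationic iridium catalyst approaches anti to the larger aryl group and delivers hydrogen to C3 trans to ring A (C3 R, 2,3-cis-3,4-trans), without cleaving the benzyl ether or the benzylic C–O bonds.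

Step 9
Reactants: 12 2-(benzyloxy)-4-[(2S,3R,4R,5S)-5-{3-methoxy-4-[(4-methylbenzenesulfonyl)oxy]phenyl}-3,4-dimethyloxolan-2-yl]phenyl 4-methylbenzenesulfonate
Product: 13 2-(benzyloxy)-4-[(2S,3R,4R,5S)-5-(4-hydroxy-3-methoxyphenyl)-3,4-dimethyloxolan-2-yl]phenol
Conditions: KOH, MeOH/THF, 60 °C; then aq. NH4Cl
Reagents that add atoms: none
Why: Saponification of both aryl sulfonates by hydroxide attack at sulfur frees the two para-phenols, while the oxolane, its four stereocentres and the benzyl ether are inert to base.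

Step 10
Reactants: 14 (S)-2-hydroxy-N-methoxy-N-methylpropanamide; 15 (3,4-dimethoxyphenyl)magnesium bromide (2.5 equiv)
Product: 16 (S)-1-(3,4-dimethoxyphenyl)-2-hydroxypropan-1-one
Conditions: THF, −20 to 0 °C; aq. NH4Cl
Reagents that add atoms: none
Why: Weinreb ketone synthesis, in which the first equivalent of Grignard reagent deprotonates the hydroxyl and the chelated tetrahedral intermediate prevents over-addition, leaving the lactate stereocentre untouched.

Step 11
Reactants: 16 (S)-1-(3,4-dimethoxyphenyl)-2-hydroxypropan-1-one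
Product: 17 (S)-1-(3,4-dimethoxyphenyl)-1-oxopropan-2-yl 4-methylbenzenesulfonate
Conditions: TsCl, Et3N, DMAP (cat.), CH2Cl2, 0 °C
Reagents that add atoms: 4-methylbenzenesulfonyl chloride (TsCl), Cc1ccc(cc1)S(Cl)(=O)=O
Why: O-sulfonylation with retention at carbon gives an α-keto electrophile whose leaving group is non-nucleophilic, so the electrophile cannot racemise by self-exchange.

Step 12
Reactants: 13 2-(benzyloxy)-4-[(2S,3R,4R,5S)-5-(4-hydroxy-3-methoxyphenyl)-3,4-dimethyloxolan-2-yl]phenol; 17 (S)-1-(3,4-dimethoxyphenyl)-1-oxopropan-2-yl 4-methylbenzenesulfonate (2.3 equiv)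
Product: 18 (2R)-2-[2-(benzyloxy)-4-[(2S,3R,4R,5S)-5-[4-{[(2R)-1-(3,4-dimethoxyphenyl)-1-oxopropan-2-yl]oxy}-3-methoxyphenyl]-3,4-dimethyloxolan-2-yl]phenoxy]-1-(3,4-dimethoxyphenyl)propan-1-one
Conditions: Cs2CO3, MeCN, 0 °C to rt
Reagents that add atoms: none
Why: Double Williamson etherification in which each phenoxide displaces the α-keto tosylate by SN2 with inversion, (S) to (R), under a mild base at low temperature to limit enolisation.

Step 13
Reactants: 18 the bis(aryloxy ketone) of step 12
Product: 19 (1R,2R)-2-[2-(benzyloxy)-4-[(2S,3R,4R,5S)-5-[4-{[(1R,2R)-1-(3,4-dimethoxyphenyl)-1-hydroxypropan-2-yl]oxy}-3-methoxyphenyl]-3,4-dimethyloxolan-2-yl]phenoxy]-1-(3,4-dimethoxyphenyl)propan-1-ol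
Conditions: n-Bu4NBH4, MeOH/CH2Cl2, −40 to −20 °C
Reagents that add atoms: none
Why: Hydride reduction with a non-chelating ammonium borohydride should follow the Felkin–Anh model (aryloxy group anti to the incoming hydride, attack past the hydrogen), giving the (1R,2R) relationship in both side chains from the (2R) ketones.

Step 14
Reactants: 19 O-benzyl manassantin B1
Product: 20 manassantin B1
Conditions: H2 (1 atm), 10% Pd/C, EtOAc, rt
Reagents that add atoms: none
Why: Hydrogenolysis of the aryl benzyl ether under neutral conditions, which is much faster than cleavage of the secondary benzylic alcohols or the benzylic ring C–O bonds, frees the ring-A phenol.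

**Compound list**

1 | 3-(benzyloxy)-4-hydroxybenzaldehyde | O=Cc1ccc(O)c(OCc2ccccc2)c1 | starting material
2 | 2-(benzyloxy)-4-formylphenyl 4-methylbenzenesulfonate | Cc1ccc(cc1)S(=O)(=O)Oc1ccc(C=O)cc1OCc1ccccc1 | intermediate
3 | 2-(benzyloxy)-4-[(1S)-1-hydroxybut-2-yn-1-yl]phenyl 4-methylbenzenesulfonate | Cc1ccc(cc1)S(=O)(=O)Oc1ccc(cc1OCc1ccccc1)[C@H](O)C#CC | intermediate
4 | 2-(benzyloxy)-4-[(1S,2Z)-1-hydroxy-2-(tributylstannyl)but-2-en-1-yl]phenyl 4-methylbenzenesulfonate | Cc1ccc(cc1)S(=O)(=O)Oc1ccc(cc1OCc1ccccc1)[C@H](O)/C([Sn](CCCC)(CCCC)CCCC)=C/C | intermediate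
5 | 2-(benzyloxy)-4-[(1S,2Z)-1-hydroxy-2-iodobut-2-en-1-yl]phenyl 4-methylbenzenesulfonate | Cc1ccc(cc1)S(=O)(=O)Oc1ccc(cc1OCc1ccccc1)[C@H](O)/C(I)=C/C | intermediate
6 | 2-(benzyloxy)-4-[(1R,2E)-1-hydroxy-2-[(4,4,5,5-tetramethyl-1,3,2-dioxaborolan-2-yl)methyl]but-2-en-1-yl]phenyl 4-methylbenzenesulfonate | Cc1ccc(cc1)S(=O)(=O)Oc1ccc(cc1OCc1ccccc1)[C@H](O)/C(CB1OC(C)(C)C(C)(C)O1)=C/C | intermediate
7 | 2-(benzyloxy)-4-[(1R,2E)-1-[(diethoxyphosphoryl)oxy]-2-[(4,4,5,5-tetramethyl-1,3,2-dioxaborolan-2-yl)methyl]but-2-en-1-yl]phenyl 4-methylbenzenesulfonate | Cc1ccc(cc1)S(=O)(=O)Oc1ccc(cc1OCc1ccccc1)[C@H](OP(=O)(OCC)OCC)/C(CB1OC(C)(C)C(C)(C)O1)=C/C | intermediate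
8 | vanillin (4-hydroxy-3-methoxybenzaldehyde) | COc1cc(C=O)ccc1O | starting material
9 | 4-formyl-2-methoxyphenyl 4-methylbenzenesulfonate | Cc1ccc(cc1)S(=O)(=O)Oc1ccc(C=O)cc1OC | intermediate
10 | 2-(benzyloxy)-4-[(1R,3R,4S)-1-[(diethoxyphosphoryl)oxy]-4-{3-methoxy-4-[(4-methylbenzenesulfonyl)oxy]phenyl}-3-methyl-2-methylidene-4-[(4,4,5,5-tetramethyl-1,3,2-dioxaborolan-2-yl)oxy]butyl]phenyl 4-methylbenzenesulfonate | Cc1ccc(cc1)S(=O)(=O)Oc1ccc(cc1OCc1ccccc1)[C@H](OP(=O)(OCC)OCC)C(=C)[C@@H](C)[C@H](OB1OC(C)(C)C(C)(C)O1)c1ccc(OS(=O)(=O)c2ccc(C)cc2)c(OC)c1 | intermediate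
11 | 2-(benzyloxy)-4-[(2S,4R,5S)-5-{3-methoxy-4-[(4-methylbenzenesulfonyl)oxy]phenyl}-4-methyl-3-methylideneoxolan-2-yl]phenyl 4-methylbenzenesulfonate | Cc1ccc(cc1)S(=O)(=O)Oc1ccc(cc1OCc1ccccc1)[C@H]1O[C@H](c2ccc(OS(=O)(=O)c3ccc(C)cc3)c(OC)c2)[C@H](C)C1=C | intermediate
12 | 2-(benzyloxy)-4-[(2S,3R,4R,5S)-5-{3-methoxy-4-[(4-methylbenzenesulfonyl)oxy]phenyl}-3,4-dimethyloxolan-2-yl]phenyl 4-methylbenzenesulfonate | Cc1ccc(cc1)S(=O)(=O)Oc1ccc(cc1OCc1ccccc1)[C@H]1O[C@H](c2ccc(OS(=O)(=O)c3ccc(C)cc3)c(OC)c2)[C@H](C)[C@H]1C | intermediate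
13 | 2-(benzyloxy)-4-[(2S,3R,4R,5S)-5-(4-hydroxy-3-methoxyphenyl)-3,4-dimethyloxolan-2-yl]phenol | Oc1ccc(cc1OCc1ccccc1)[C@H]1O[C@H](c2ccc(O)c(OC)c2)[C@H](C)[C@H]1C | intermediate
14 | (S)-2-hydroxy-N-methoxy-N-methylpropanamide | C[C@H](O)C(=O)N(C)OC | starting material
15 | (3,4-dimethoxyphenyl)magnesium bromide | COc1ccc([Mg]Br)cc1OC | starting material
16 | (S)-1-(3,4-dimethoxyphenyl)-2-hydroxypropan-1-one | C[C@H](O)C(=O)c1ccc(OC)c(OC)c1 | intermediate
17 | (S)-1-(3,4-dimethoxyphenyl)-1-oxopropan-2-yl 4-methylbenzenesulfonate | C[C@H](OS(=O)(=O)c1ccc(C)cc1)C(=O)c1ccc(OC)c(OC)c1 | intermediate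
18 | (2R)-2-[2-(benzyloxy)-4-[(2S,3R,4R,5S)-5-[4-{[(2R)-1-(3,4-dimethoxyphenyl)-1-oxopropan-2-yl]oxy}-3-methoxyphenyl]-3,4-dimethyloxolan-2-yl]phenoxy]-1-(3,4-dimethoxyphenyl)propan-1-one | COc1ccc(C(=O)[C@@H](C)Oc2ccc([C@H]3O[C@H](c4ccc(O[C@H](C)C(=O)c5ccc(OC)c(OC)c5)c(OC)c4)[C@H](C)[C@H]3C)cc2OCc2ccccc2)cc1OC | intermediate
19 | O-benzyl manassantin B1: (1R,2R)-2-[2-(benzyloxy)-4-[(2S,3R,4R,5S)-5-[4-{[(1R,2R)-1-(3,4-dimethoxyphenyl)-1-hydroxypropan-2-yl]oxy}-3-methoxyphenyl]-3,4-dimethyloxolan-2-yl]phenoxy]-1-(3,4-dimethoxyphenyl)propan-1-ol | COc1ccc([C@@H](O)[C@@H](C)Oc2ccc([C@H]3O[C@H](c4ccc(O[C@H](C)[C@H](O)c5ccc(OC)c(OC)c5)c(OC)c4)[C@H](C)[C@H]3C)cc2OCc2ccccc2)cc1OC | intermediate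
20 | manassantin B1 | COc1ccc([C@@H](O)[C@@H](C)Oc2ccc([C@H]3O[C@H](c4ccc(O[C@H](C)[C@H](O)c5ccc(OC)c(OC)c5)c(OC)c4)[C@H](C)[C@H]3C)cc2O)cc1OC | target

**Step count and risks**

Total step count: 14. Longest linear sequence: 11 steps (steps 1, 2, 3, 4, 5, 7, 8, 9, 12, 13, 14).

The three steps most likely to fail:

Step 7 (key step). What may go wrong: ionisation or allylic transposition of the phosphate in 7 or 10 before ring closure, which would scramble C2; transfer of the phosphoryl group to the new alkoxide; or erosion of facial selectivity if the catalyst and the stereocentre of 7 are mismatched. Fallback: the two bond formations are separated and the phosphate is avoided. Setting out from 6 and 9, the same phosphoric acid-catalysed crotylboration with aqueous work-up would give the diol 2-(benzyloxy)-4-[(1R,3R,4S)-1,4-dihydroxy-4-{3-methoxy-4-[(4-methylbenzenesulfonyl)oxy]phenyl}-3-methyl-2-methylidenebutyl]phenyl 4-methylbenzenesulfonate F1. Mitsunobu cyclodehydration (PPh3, DIAD, THF, 0 °C) should then close the ring by SN2 with inversion at the carbinol carbon that is both allylic and benzylic, since the oxyphosphonium ions equilibrate and only the doubly activated centre is readily displaced. This comes back to the route at 11.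

Step 8. What may go wrong: insufficient discrimination between the two alkene faces (aryl on C2 against methyl on C4), or migration of the double bond into the ring, which would erase C2. Fallback: C3 is set under thermodynamic control next to a carbonyl group and ring A is added afterwards. Setting out from 9, allylboration–lactonization with ethyl (2E)-2-[(4,4,5,5-tetramethyl-1,3,2-dioxaborolan-2-yl)methyl]but-2-enoate (same phosphoric acid, then TsOH) would give (4R,5S)-5-{3-methoxy-4-[(4-methylbenzenesulfonyl)oxy]phenyl}-4-methyl-3-methylideneoxolan-2-one F2. Hydrogenation (H2, Pd/C) and equilibration with DBU would give the 3,4-trans-4,5-cis lactone (3R,4R,5S)-5-{3-methoxy-4-[(4-methylbenzenesulfonyl)oxy]phenyl}-3,4-dimethyloxolan-2-one F3. DIBAL-H at −78 °C would give the lactol (3R,4R,5S)-5-{3-methoxy-4-[(4-methylbenzenesulfonyl)oxy]phenyl}-3,4-dimethyloxolan-2-ol F4, and PhSO2H/CaCl2 the sulfone 2-methoxy-4-[(2S,3R,4R)-3,4-dimethyl-5-(phenylsulfonyl)oxolan-2-yl]phenyl 4-methylbenzenesulfonate F5. Addition of the arylzinc bromide prepared from 2-(benzyloxy)-4-bromophenyl 4-methylbenzenesulfonate (iPrMgCl·LiCl, then ZnBr2) to the oxocarbenium ion from F5 should place ring A cis to the C3 methyl by inside attack on the envelope. This comes back to the route at 12.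

Step 4. What may go wrong: protonolysis of the zinc reagent by the free hydroxyl, slow transmetalation at the hindered trisubstituted alkenyl iodide, or loss of the allylboronate on palladium. Fallback: the crotylboronate is built from a diene instead of an alkyne. Setting out from 2, chiral phosphoric acid-catalysed homoallenylboration with 2-(buta-2,3-dien-1-yl)-4,4,5,5-tetramethyl-1,3,2-dioxaborolane would give the dienyl carbinol 2-(benzyloxy)-4-[(1R)-1-hydroxy-2-methylidenebut-3-en-1-yl]phenyl 4-methylbenzenesulfonate F6. Pd(PPh3)4-catalysed 1,4-hydroboration with catecholborane through the s-cis diene, followed by exchange with pinacol, should give the allylboronate with the methyl cis to CH2B. This comes back to the route at 6.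

**Further compounds**

F1 | step 7 | 2-(benzyloxy)-4-[(1R,3R,4S)-1,4-dihydroxy-4-{3-methoxy-4-[(4-methylbenzenesulfonyl)oxy]phenyl}-3-methyl-2-methylidenebutyl]phenyl 4-methylbenzenesulfonate | Cc1ccc(cc1)S(=O)(=O)Oc1ccc(cc1OCc1ccccc1)[C@H](O)C(=C)[C@@H](C)[C@H](O)c1ccc(OS(=O)(=O)c2ccc(C)cc2)c(OC)c1
F2 | step 8 | (4R,5S)-5-{3-methoxy-4-[(4-methylbenzenesulfonyl)oxy]phenyl}-4-methyl-3-methylideneoxolan-2-one | O=C1O[C@H](c2ccc(OS(=O)(=O)c3ccc(C)cc3)c(OC)c2)[C@H](C)C1=C
F3 | step 8 | (3R,4R,5S)-5-{3-methoxy-4-[(4-methylbenzenesulfonyl)oxy]phenyl}-3,4-dimethyloxolan-2-one | O=C1O[C@H](c2ccc(OS(=O)(=O)c3ccc(C)cc3)c(OC)c2)[C@H](C)[C@H]1C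
F4 | step 8 | (3R,4R,5S)-5-{3-methoxy-4-[(4-methylbenzenesulfonyl)oxy]phenyl}-3,4-dimethyloxolan-2-ol (anomeric mixture) | OC1O[C@H](c2ccc(OS(=O)(=O)c3ccc(C)cc3)c(OC)c2)[C@H](C)[C@H]1C
F5 | step 8 | 2-methoxy-4-[(2S,3R,4R)-3,4-dimethyl-5-(phenylsulfonyl)oxolan-2-yl]phenyl 4-methylbenzenesulfonate (epimers at the sulfonyl carbon) | O=S(=O)(c1ccccc1)C1O[C@H](c2ccc(OS(=O)(=O)c3ccc(C)cc3)c(OC)c2)[C@H](C)[C@H]1C
F6 | step 4 | 2-(benzyloxy)-4-[(1R)-1-hydroxy-2-methylidenebut-3-en-1-yl]phenyl 4-methylbenzenesulfonate | Cc1ccc(cc1)S(=O)(=O)Oc1ccc(cc1OCc1ccccc1)[C@H](O)C(=C)C=C
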